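**Retrosynthetic overview**

1. Feature: in ring A (the cyclohexadienone ring) the ring ketone carbon, the neighbouring ring carbon with its acetyl group, and the enol carbon with its oxygen next to the bridge-bearing carbon form a 2-acetyl-1,3-dione. It is carried through the route as a 3-methylisoxazole-4-carboxylate (ester carbon = ring ketone carbon; isoxazole 4-carbon = acetyl-bearing carbon; isoxazole 5-carbon and ring oxygen = enol carbon and its oxygen; isoxazole 3-carbon with its methyl = acetyl group).
2. Last disconnections: hydrogenolysis of two benzyl ethers on ring B, hydrolysis of an enaminone, and reductive N–O cleavage of a 1,2-benzisoxazol-4-one.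
3. Key disconnection: the bond in ring A between the CMe2 carbon and the ring ketone carbon, a Claisen closure of an isopropyl ketone enolate onto the isoxazole ester, which closes ring A and creates the quaternary carbon.
4. The open-chain keto ester comes from C-benzylation (bond between the future bridge-bearing carbon of ring A and the bridge CH2) of an isoxazol-5-ylmethyl isopropyl ketone with the ring-B benzylic bromide. The ketone comes from lateral lithiation and acylation of ethyl 3,5-dimethylisoxazole-4-carboxylate. The bromide comes from 2,4,6-trihydroxytoluene by formylation, para-O-methylation, Friedel–Crafts butyrylation, benzylation, reduction and bromination.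
5. Ring order: ring B and the isoxazole are bought; ring A is the only ring formed (key step); the isoxazole ring is opened after it.

Key step: step 9

**Remarks on the chemistry**

- The target has no stereocentre and is drawn as one enol tautomer. The only stereocentre on the way (the CH of the key-step precursor) is carried as the racemate and becomes sp2 in the ring closure.
- The isobutyryl group is delivered from commercial N-methoxy-N-methylisobutyramide, so that the acidic ketone product is released only on work-up.
- The isoxazole is acylated first and benzylated second, so the butyryl ketone of ring B never meets an amide base.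
- The enaminone is hydrolysed in alkali while ring B is still benzylated, because free methylene-bridged acylphloroglucinols exchange their halves in alkali. The end game therefore has three steps.

**Route**

Step 1
Reactants: 1 2,4,6-trihydroxytoluene
Product: 3 2,4,6-trihydroxy-3-methylbenzaldehyde, via aryl iminium chloride 2 (not isolated)
Conditions: POCl3 (1.1 equiv), DMF (1.2 equiv), EtOAc, 0 °C → rt; then H2O, 50 °C
Reagents that add atoms: N,N-dimethylformamide CN(C)C=O; water O
Why: Vilsmeier–Haack formylation at one of the two equivalent free positions of the phloroglucinol ring; the iminium group formed deactivates the ring against a second formylation.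

Step 2
Reactants: 3 2,4,6-trihydroxy-3-methylbenzaldehyde
Product: 4 2,6-dihydroxy-4-methoxy-3-methylbenzaldehyde
Conditions: Me2SO4 (1.0 equiv), K2CO3 (1.0 equiv), acetone, rt
Reagents that add atoms: dimethyl sulfate COS(=O)(=O)OC
Why: Williamson-type O-methylation; the hydroxyl para to the formyl group is the most acidic and the only one not hydrogen-bonded to the carbonyl, so one equivalent of dimethyl sulfate should methylate it first.

Step 3
Reactants: 4 2,6-dihydroxy-4-methoxy-3-methylbenzaldehyde; 5 butyryl chloride
Product: 6 3-butanoyl-2,6-dihydroxy-4-methoxy-5-methylbenzaldehyde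
Conditions: AlCl3 (3.5 equiv), PhNO2/CH2Cl2, 0 °C → rt; then ice/aq. HCl
Reagents that add atoms: none
Why: Friedel–Crafts acylation at the only free ring position, which is ortho or para to all three oxygen substituents and so remains nucleophilic despite the formyl group; the mild temperature is chosen to spare the methyl ether.

Step 4
Reactants: 6 3-butanoyl-2,6-dihydroxy-4-methoxy-5-methylbenzaldehyde
Product: 7 2,6-bis(benzyloxy)-3-butanoyl-4-methoxy-5-methylbenzaldehyde
Conditions: BnBr (2.6 equiv), K2CO3 (3 equiv), Bu4NI (cat.), DMF, 65 °C
Reagents that add atoms: benzyl bromide BrCc1ccccc1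
Why: Williamson etherification; the ring is fully substituted, so no C-benzylation can compete, and warm DMF with iodide catalysis should overcome the chelation of the two ortho hydroxyls.

Step 5
Reactants: 7 2,6-bis(benzyloxy)-3-butanoyl-4-methoxy-5-methylbenzaldehyde
Product: 8 1-[2,4-bis(benzyloxy)-3-(hydroxymethyl)-6-methoxy-5-methylphenyl]butan-1-one
Conditions: NaBH4 (0.35 equiv), THF/MeOH, −20 → 0 °C
Reagents that add atoms: none
Why: Chemoselective hydride reduction; the aldehyde is far more electrophilic than the di-ortho-substituted aryl ketone, so a limited charge of NaBH4 at low temperature should stop at the benzylic alcohol.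

Step 6
Reactants: 8 1-[2,4-bis(benzyloxy)-3-(hydroxymethyl)-6-methoxy-5-methylphenyl]butan-1-one
Product: 9 1-[2,4-bis(benzyloxy)-3-(bromomethyl)-6-methoxy-5-methylphenyl]butan-1-one
Conditions: CBr4, PPh3, CH2Cl2, 0 °C
Reagents that add atoms: carbon tetrabromide BrC(Br)(Br)Br
Why: Appel bromination under neutral conditions, fast for an electron-rich benzylic alcohol and harmless to the benzyl ethers and the ketone; the bromide is used at once without storage.

Step 7
Reactants: 10 ethyl 3,5-dimethylisoxazole-4-carboxylate; 11 N-methoxy-N-methylisobutyramide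
Product: 13 ethyl 3-methyl-5-(3-methyl-2-oxobutyl)isoxazole-4-carboxylate, via lateral lithio isoxazole 12 (not isolated)
Conditions: LiN(iPr)2 (1.05 equiv), THF, −78 °C; then 11, −78 → 0 °C; aq. NH4Cl
Reagents that add atoms: none
Why: Lateral metalation–acylation (Weinreb ketone synthesis): the amide base removes a proton only from the 5-methyl group, whose anion is a vinylogous ester enolate through the ring C=C bond, and the chelated tetrahedral adduct releases the ketone only on work-up, so the more acidic product cannot quench the anion.

Step 8
Reactants: 13 ethyl 3-methyl-5-(3-methyl-2-oxobutyl)isoxazole-4-carboxylate; 9 1-[2,4-bis(benzyloxy)-3-(bromomethyl)-6-methoxy-5-methylphenyl]butan-1-one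
Product: 14 ethyl 5-{1-[2,6-bis(benzyloxy)-3-butanoyl-4-methoxy-5-methylphenyl]-4-methyl-3-oxopentan-2-yl}-3-methylisoxazole-4-carboxylate (racemic)
Conditions: Cs2CO3 (1.2 equiv), MeCN, 0 °C → rt
Reagents that add atoms: none
Why: C-Alkylation of a doubly stabilised carbanion (ketone plus ester-bearing isoxazole) with a benzylic bromide under carbonate conditions that leave the butyryl ketone alone; the new stereocentre forms as a racemate and is removed in step 9.

Step 9
Reactants: 14 ethyl 5-{1-[2,6-bis(benzyloxy)-3-butanoyl-4-methoxy-5-methylphenyl]-4-methyl-3-oxopentan-2-yl}-3-methylisoxazole-4-carboxylate (racemic)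
Product: 15 7-{[2,6-bis(benzyloxy)-3-butanoyl-4-methoxy-5-methylphenyl]methyl}-6-hydroxy-3,5,5-trimethyl-1,2-benzisoxazol-4(5H)-one
Conditions: KOtBu (3 equiv), THF, 0 → 60 °C; then 1 M HCl
Reagents that add atoms: none
Why: One equivalent of KOtBu turns 14 into the benzylic enolate at the CH between the isoxazole and the ketone, which cannot C-acylate (a four-membered ring would result) and whose O-acylation to an enol lactone is undone by the alkoxide present, while the excess base reversibly forms the less stable isopropyl enolate, whose tertiary carbon adds to the carbonyl of the isoxazole ester and expels ethoxide, making the bond between the CMe2 carbon and the ring ketone carbon of ring A and with it the quaternary centre. The closest known reaction type is the Claisen (Dieckmann-type) closure of a ketone enolate onto an isoxazole-4-carboxylate to give a 1,2-benzisoxazol-4-one, and the use of a minor ketone enolate while a more acidic site rests as its anion is that of the Michael–Claisen route to cyclohexane-1,3-diones. Ring A closes in the 6-(enolendo)-exo-trig mode. No stereocentre is formed, and the racemic centre of 14 becomes the sp2 bridge-bearing carbon of ring A. The selectivity needed is closure through the isopropyl enolate and not the benzylic one; it is secured by ring size (only the isopropyl carbon reaches the ester through a six-membered transition state) and by the isoxazole, which keeps the acceptor a non-enolisable ester. The product is a vinylogous acid that is deprotonated as it forms, which pulls the proton-transfer and addition equilibria forward.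

Step 10
Reactants: 15 7-{[2,6-bis(benzyloxy)-3-butanoyl-4-methoxy-5-methylphenyl]methyl}-6-hydroxy-3,5,5-trimethyl-1,2-benzisoxazol-4(5H)-one
Product: 16 2-(1-aminoethylidene)-4-{[2,6-bis(benzyloxy)-3-butanoyl-4-methoxy-5-methylphenyl]methyl}-5-hydroxy-6,6-dimethylcyclohex-4-ene-1,3-dione
Conditions: Mo(CO)6 (1 equiv), MeCN/H2O, 80 °C
Reagents that add atoms: none
Why: Reductive N–O cleavage of the isoxazole by Mo(CO)6 in wet acetonitrile, a known chemoselective opening to the β-enaminoketone that leaves benzyl ethers and ketones intact.

Step 11
Reactants: 16 2-(1-aminoethylidene)-4-{[2,6-bis(benzyloxy)-3-butanoyl-4-methoxy-5-methylphenyl]methyl}-5-hydroxy-6,6-dimethylcyclohex-4-ene-1,3-dione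
Product: 17 2-acetyl-4-{[2,6-bis(benzyloxy)-3-butanoyl-4-methoxy-5-methylphenyl]methyl}-3,5-dihydroxy-6,6-dimethylcyclohexa-2,4-dien-1-one
Conditions: 2 M aq. NaOH, EtOH, 70 °C; then 1 M HCl
Reagents that add atoms: water O
Why: Hydrolysis of the vinylogous amide by addition of hydroxide and loss of ammonia, the usual passage from an enamino-dione to a 2-acyl-1,3-dione; with ring B still benzylated, the base-induced exchange of methylene-bridged halves that free phloroglucinols undergo cannot start.

Step 12
Reactants: 17 2-acetyl-4-{[2,6-bis(benzyloxy)-3-butanoyl-4-methoxy-5-methylphenyl]methyl}-3,5-dihydroxy-6,6-dimethylcyclohexa-2,4-dien-1-one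
Product: 18 Aspidin AB
Conditions: H2 (1 atm), 10% Pd/C, EtOAc, rt
Reagents that add atoms: none
Why: Catalytic hydrogenolysis of the two aryl benzyl ethers under neutral conditions; the chelated aryl ketone and the fully substituted enol double bonds should not be reduced at atmospheric pressure.

**Compound list**

1 | 2,4,6-trihydroxytoluene | Cc1c(O)cc(O)cc1O | starting material
2 | (2,4,6-trihydroxy-3-methylbenzylidene)dimethyliminium chloride | C[N+](C)=Cc1c(O)cc(O)c(C)c1O.[Cl-] | intermediate (not isolated)
3 | 2,4,6-trihydroxy-3-methylbenzaldehyde | O=Cc1c(O)cc(O)c(C)c1O | intermediate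
4 | 2,6-dihydroxy-4-methoxy-3-methylbenzaldehyde | O=Cc1c(O)cc(OC)c(C)c1O | intermediate
5 | butyryl chloride | CCCC(Cl)=O | starting material
6 | 3-butanoyl-2,6-dihydroxy-4-methoxy-5-methylbenzaldehyde | CCCC(=O)c1c(O)c(C=O)c(O)c(C)c1OC | intermediate
7 | 2,6-bis(benzyloxy)-3-butanoyl-4-methoxy-5-methylbenzaldehyde | CCCC(=O)c1c(OCc2ccccc2)c(C=O)c(OCc2ccccc2)c(C)c1OC | intermediate
8 | 1-[2,4-bis(benzyloxy)-3-(hydroxymethyl)-6-methoxy-5-methylphenyl]butan-1-one | CCCC(=O)c1c(OCc2ccccc2)c(CO)c(OCc2ccccc2)c(C)c1OC | intermediate
9 | 1-[2,4-bis(benzyloxy)-3-(bromomethyl)-6-methoxy-5-methylphenyl]butan-1-one | CCCC(=O)c1c(OCc2ccccc2)c(CBr)c(OCc2ccccc2)c(C)c1OC | intermediate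
10 | ethyl 3,5-dimethylisoxazole-4-carboxylate | CCOC(=O)c1c(C)noc1C | starting material
11 | N-methoxy-N-methylisobutyramide | CC(C)C(=O)N(C)OC | starting material
12 | [4-(ethoxycarbonyl)-3-methylisoxazol-5-yl]methyllithium | [Li]Cc1onc(C)c1C(=O)OCC | intermediate (not isolated)
13 | ethyl 3-methyl-5-(3-methyl-2-oxobutyl)isoxazole-4-carboxylate | CCOC(=O)c1c(C)noc1CC(=O)C(C)C | intermediate
14 | ethyl 5-{1-[2,6-bis(benzyloxy)-3-butanoyl-4-methoxy-5-methylphenyl]-4-methyl-3-oxopentan-2-yl}-3-methylisoxazole-4-carboxylate (racemic) | CCOC(=O)c1c(C)noc1C(Cc1c(OCc2ccccc2)c(C(=O)CCC)c(OC)c(C)c1OCc1ccccc1)C(=O)C(C)C | intermediate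
15 | 7-{[2,6-bis(benzyloxy)-3-butanoyl-4-methoxy-5-methylphenyl]methyl}-6-hydroxy-3,5,5-trimethyl-1,2-benzisoxazol-4(5H)-one | Cc1noc2c1C(=O)C(C)(C)C(O)=C2Cc1c(OCc2ccccc2)c(C(=O)CCC)c(OC)c(C)c1OCc1ccccc1 | intermediate
16 | 2-(1-aminoethylidene)-4-{[2,6-bis(benzyloxy)-3-butanoyl-4-methoxy-5-methylphenyl]methyl}-5-hydroxy-6,6-dimethylcyclohex-4-ene-1,3-dione (tautomeric, alkene geometry not fixed) | CC(N)=C1C(=O)C(C)(C)C(O)=C(Cc2c(OCc3ccccc3)c(C(=O)CCC)c(OC)c(C)c2OCc2ccccc2)C1=O | intermediate
17 | 2-acetyl-4-{[2,6-bis(benzyloxy)-3-butanoyl-4-methoxy-5-methylphenyl]methyl}-3,5-dihydroxy-6,6-dimethylcyclohexa-2,4-dien-1-one | CCCC(=O)c1c(OCc2ccccc2)c(CC2=C(O)C(C)(C)C(=O)C(C(C)=O)=C2O)c(OCc2ccccc2)c(C)c1OC | intermediate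
18 | Aspidin AB | CCCC(=O)c1c(O)c(CC2=C(O)C(C)(C)C(=O)C(C(C)=O)=C2O)c(O)c(C)c1OC | target

**Step count**

Total: 12 steps. Longest linear sequence: 11 steps (steps 1–6, then 8–12); step 7 is the one-step side branch.

**Steps most likely to fail**

Step 9 (key ring closure). The substrate may rest as the benzylic enolate or drain into the O-acylated enol lactone, so that closure at the hindered tertiary carbon is too slow and retro-Claisen or decomposition takes over on heating. The fallback closes ring A from the other side, at the bond between the bridge-bearing carbon and the neighbouring enol carbon, where the nucleophile is the most acidic carbon. It sets out from 10 and returns at 15. Saponification of 10 (LiOH, THF/H2O) would give 3,5-dimethylisoxazole-4-carboxylic acid F1, and (COCl)2 with catalytic DMF would give 3,5-dimethylisoxazole-4-carbonyl chloride F2. Acylation of the lithium enolate of methyl isobutyrate (LiN(iPr)2, THF, −78 °C) with F2 would give methyl 3-(3,5-dimethylisoxazol-4-yl)-2,2-dimethyl-3-oxopropanoate F3, in which the CMe2 carbon and its bond to the future ring ketone carbon are already in place. LiN(SiMe3)2 (2 equiv) would deprotonate the 5-methyl group and the lateral carbanion would close onto the methyl ester (Dieckmann condensation) to give 6-hydroxy-3,5,5-trimethyl-1,2-benzisoxazol-4(5H)-one F4. C-Alkylation of F4 at its 7-position with bromide 9 (K2CO3, aqueous acetone, to favour carbon over oxygen) would return to 15.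

Step 3 (Friedel–Crafts butyrylation of the aldehyde). The aldehyde may condense with the electron-rich ring under the Lewis acid, or the methyl ether ortho to the new ketone may be cleaved. The fallback introduces the butyryl group first and the formyl group last. It sets out from 1 and 5 and returns at 7. Acylation of 1 with 5 (AlCl3, PhNO2) would give 1-(2,4,6-trihydroxy-3-methylphenyl)butan-1-one F5. Two equivalents of benzyl bromide (K2CO3, DMF) should etherify the para hydroxyl and the less hindered ortho hydroxyl, leaving the chelated hydroxyl next to the methyl group, to give 1-[4,6-bis(benzyloxy)-2-hydroxy-3-methylphenyl]butan-1-one F6. Methylation (Me2SO4, K2CO3, acetone, reflux) would give 1-[4,6-bis(benzyloxy)-2-methoxy-3-methylphenyl]butan-1-one F7. Vilsmeier–Haack formylation of F7 at the one free position, between the benzyloxy groups (POCl3, DMF, 0 °C → rt, kept cold so that the hindered ketone is not attacked), would pass through {[2,6-bis(benzyloxy)-3-butanoyl-4-methoxy-5-methylphenyl]methylidene}dimethyliminium chloride F8, whose hydrolysis on aqueous work-up would return to 7.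

Step 8 (C-benzylation). The electron-rich benzylic bromide may solvolyse before it is captured, or the ambident enolate may be alkylated on oxygen. The fallback joins the fragments at the aldehyde oxidation level and needs neither 8 nor 9. It sets out from 7 and 13 and returns at 14. Knoevenagel condensation of 7 with 13 (piperidine, AcOH, toluene, reflux with water removal) would give ethyl 5-{1-[2,6-bis(benzyloxy)-3-butanoyl-4-methoxy-5-methylphenyl]-4-methyl-3-oxopent-1-en-2-yl}-3-methylisoxazole-4-carboxylate F9. Conjugate reduction of this doubly activated alkene with Hantzsch ester (EtOH, 60 °C), which leaves the aryl ketone alone, would give 14.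

**Further compounds**

F1 | step 9 | 3,5-dimethylisoxazole-4-carboxylic acid | Cc1noc(C)c1C(=O)O
F2 | step 9 | 3,5-dimethylisoxazole-4-carbonyl chloride | Cc1noc(C)c1C(=O)Cl
F3 | step 9 | methyl 3-(3,5-dimethylisoxazol-4-yl)-2,2-dimethyl-3-oxopropanoate | COC(=O)C(C)(C)C(=O)c1c(C)noc1C
F4 | step 9 | 6-hydroxy-3,5,5-trimethyl-1,2-benzisoxazol-4(5H)-one | Cc1noc2c1C(=O)C(C)(C)C(O)=C2
F5 | step 3 | 1-(2,4,6-trihydroxy-3-methylphenyl)butan-1-one | CCCC(=O)c1c(O)cc(O)c(C)c1O
F6 | step 3 | 1-[4,6-bis(benzyloxy)-2-hydroxy-3-methylphenyl]butan-1-one | CCCC(=O)c1c(OCc2ccccc2)cc(OCc2ccccc2)c(C)c1O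
F7 | step 3 | 1-[4,6-bis(benzyloxy)-2-methoxy-3-methylphenyl]butan-1-one | CCCC(=O)c1c(OCc2ccccc2)cc(OCc2ccccc2)c(C)c1OC
F8 | step 3 | {[2,6-bis(benzyloxy)-3-butanoyl-4-methoxy-5-methylphenyl]methylidene}dimethyliminium chloride | CCCC(=O)c1c(OCc2ccccc2)c(C=[N+](C)C)c(OCc2ccccc2)c(C)c1OC.[Cl-]
F9 | step 8 | ethyl 5-{1-[2,6-bis(benzyloxy)-3-butanoyl-4-methoxy-5-methylphenyl]-4-methyl-3-oxopent-1-en-2-yl}-3-methylisoxazole-4-carboxylate (mixture of alkene isomers) | CCOC(=O)c1c(C)noc1C(=Cc1c(OCc2ccccc2)c(C(=O)CCC)c(OC)c(C)c1OCc1ccccc1)C(=O)C(C)C
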